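**Plan**
- Cuts, from the tetronate end: the exocyclic C5=C bond of the tetronate (aldol, then dehydration), the O1–C2 bond of furan A, the alkenyl–alkynyl bond beside it (Sonogashira), and the bond from C4 of furan A to the chain (carbomagnesiation). In the chain, the C–CH3 and =CH–CH2 bonds at the E-alkene (carboalumination, oxirane) and one CH2–CH2 bond two atoms from the stereocentre (copper coupling).
- Enabling feature: furan A is substituted only at C2 (the CH2 bridge to C3 of furan B) and at C4 (the chain). Its O1, C5, C4, C3, C2 and the bridge carbon therefore map one for one onto HO, C1, C2, C3, C4 and C5 of a (Z)-2-en-4-yn-1-ol that already carries furan B on C5.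
- Forward order: the chain grows outward from the stereocentre. Furan B is bought as furan-3-carbaldehyde and joined as its alkyne, furan A closes next, and the purchased tetronic acid ring is attached last.
- Stereochemistry: the R centre is bought in (S)-3-bromo-2-methylpropan-1-ol, and no bond to it is ever made or broken (only the descriptor changes). The E-alkene comes from syn-methylalumination, the Z-enynol from chelate-directed anti-carbomagnesiation, and the Z-ylidene from E1cB elimination under allylic strain.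

Key step: step 9

Remark: the target is handled as the 4-hydroxy enol tautomer written in its SMILES. TBS = tert-butyldimethylsilyl.

**Step 1**
Reactants: 1 (S)-3-bromo-2-methylpropan-1-ol
Product: 2 [(2S)-3-bromo-2-methylpropoxy](tert-butyl)dimethylsilane
Conditions: TBSCl, imidazole, CH2Cl2, 0 °C to rt
Reagents that add atoms: tert-butyldimethylsilyl chloride, CC(C)(C)[Si](C)(C)Cl
Why: Imidazole-promoted silylation of a primary alcohol leaves the bromide alone and carries the stereocentre, which bears no reacting bond, through unchanged.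

**Step 2**
Reactants: 2 [(2S)-3-bromo-2-methylpropoxy](tert-butyl)dimethylsilane; 3 (4-bromobut-1-yn-1-yl)trimethylsilane
Product: 5 tert-butyldimethyl{[(2R)-2-methyl-7-(trimethylsilyl)hept-6-yn-1-yl]oxy}silane, via butynyl Grignard reagent 4 (not isolated)
Conditions: 3, Mg, THF, 40 °C; then 2, Li2CuCl4 (5 mol %), NMP, THF, 0 °C to rt
Reagents that add atoms: none
Why: Kochi-type copper-catalysed alkyl–alkyl cross-coupling of a primary Grignard reagent with a primary bromide is long established for β-methyl-branched 3-oxygenated propyl halides; the C–Br carbon is not stereogenic and the silyl cap blocks the acidic alkyne position.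

**Step 3**
Reactants: 5 tert-butyldimethyl{[(2R)-2-methyl-7-(trimethylsilyl)hept-6-yn-1-yl]oxy}silane
Product: 6 tert-butyldimethyl{[(2R)-2-methylhept-6-yn-1-yl]oxy}silane
Conditions: K2CO3 (0.2 equiv), MeOH, rt
Reagents that add atoms: none
Why: Base-catalysed methanolysis (protiodesilylation) cleaves only the C(sp)–Si bond, because an alkynyl anion leaves far more readily than an alkoxide, so the TBS ether stays.

**Step 4**
Reactants: 6 tert-butyldimethyl{[(2R)-2-methylhept-6-yn-1-yl]oxy}silane; 7 oxirane
Product: 10 (3E,8R)-9-(TBSO)-4,8-dimethylnon-3-en-1-ol, via alkenyldimethylalane 8 (not isolated), via lithium alkenylalanate 9 (not isolated)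
Conditions: Me3Al, Cp2ZrCl2 (25 mol %), CH2Cl2, 0 °C to rt; evaporate; n-BuLi, hexane, 0 °C; 7, THF, 0 °C to rt; aq Rochelle salt
Reagents that add atoms: trimethylaluminium, C[Al](C)C
Why: Negishi zirconium-catalysed methylalumination adds CH3 and Al syn across the terminal alkyne with aluminium on the end carbon, which fixes the E geometry, and the more nucleophilic butyl ate complex 9 then opens oxirane with retention at the alkenyl carbon.

**Step 5**
Reactants: 10 (3E,8R)-9-(TBSO)-4,8-dimethylnon-3-en-1-ol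
Product: 11 {[(2R,6E)-9-bromo-2,6-dimethylnon-6-en-1-yl]oxy}(tert-butyl)dimethylsilane
Conditions: CBr4, PPh3, CH2Cl2, 0 °C
Reagents that add atoms: carbon tetrabromide, BrC(Br)(Br)Br
Why: In the Appel reaction bromide displaces the oxyphosphonium ion by SN2 at a primary carbon under nearly neutral conditions that leave the TBS ether and the alkene untouched.

**Step 6**
Reactants: 11 {[(2R,6E)-9-bromo-2,6-dimethylnon-6-en-1-yl]oxy}(tert-butyl)dimethylsilane; 12 prop-2-yn-1-ol
Product: 16 (2Z)-2-[(3E,8R)-9-(TBSO)-4,8-dimethylnon-3-en-1-yl]-3-iodoprop-2-en-1-ol, via chain Grignard reagent 13 (not isolated), via chloromagnesium propynolate 14 (not isolated), via oxamagnesacycle 15 (not isolated)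
Conditions: 11, Mg, THF, 40 °C; separately 12, i-PrMgCl (1.0 equiv), THF, −40 °C; combine, CuI (15 mol %), −10 °C to rt; I2, THF, −40 to 0 °C; aq work-up
Reagents that add atoms: iodine, II
Why: In the copper-catalysed anti-carbomagnesiation of a propargylic magnesium alkoxide the alkyl group goes to the internal alkyne carbon and magnesium ends on the terminal carbon, cis to the CH2O arm inside chelate 15, so iodinolysis with retention fixes the Z geometry while the sacrificial i-PrMgCl saves one equivalent of the chain reagent.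

**Step 7**
Reactants: 17 furan-3-carbaldehyde
Product: 18 3-ethynylfuran
Conditions: dimethyl (1-diazo-2-oxopropyl)phosphonate, K2CO3, MeOH, 0 °C to rt; kept as an Et2O solution
Reagents that add atoms: dimethyl (1-diazo-2-oxopropyl)phosphonate, COP(=O)(OC)C(=[N+]=[N-])C(C)=O
Why: In the Ohira–Bestmann variant of the Seyferth–Gilbert homologation, methanolysis frees the diazomethylphosphonate anion, which olefinates the aldehyde, and loss of N2 with a 1,2-hydrogen shift gives the terminal alkyne.

**Step 8**
Reactants: 16 (2Z)-2-[(3E,8R)-9-(TBSO)-4,8-dimethylnon-3-en-1-yl]-3-iodoprop-2-en-1-ol; 18 3-ethynylfuran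
Product: 19 (2Z)-2-[(3E,8R)-9-(TBSO)-4,8-dimethylnon-3-en-1-yl]-5-(furan-3-yl)pent-2-en-4-yn-1-ol
Conditions: PdCl2(PPh3)2 (3 mol %), CuI (6 mol %), Et3N, THF, rt, degassed
Reagents that add atoms: none
Why: Sonogashira coupling of an alkenyl iodide at room temperature keeps the alkene geometry and tolerates the free allylic alcohol, the TBS ether and the furan.

**Step 9**
Reactants: 19 (2Z)-2-[(3E,8R)-9-(TBSO)-4,8-dimethylnon-3-en-1-yl]-5-(furan-3-yl)pent-2-en-4-yn-1-ol
Product: 21 tert-butyl{[(2R,6E)-9-[5-(furan-3-ylmethyl)furan-3-yl]-2,6-dimethylnon-6-en-1-yl]oxy}dimethylsilane, via ylidene-dihydrofuran 20 (not isolated)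
Conditions: (Ph3P)AuCl (2 mol %), AgOTf (2 mol %), THF, rt, dark
Reagents that add atoms: none
Why: Chloride abstraction by AgOTf gives Ph3PAu+ (monovalent gold), which binds the C4≡C5 triple bond of 19 so that the cis hydroxyl adds anti to the proximal carbon C4 and forms the O1–C2 bond of furan A. Protodeauration of the alkenylgold species gives the Z-configured ylidene-dihydrofuran 20, and a proton-relayed 1,3-hydrogen shift from the ring OCH2 to the exocyclic carbon aromatises it, which turns the former distal alkyne carbon into the CH2 bridge to furan B. The closest known reaction type is this very one, the gold-catalysed cycloisomerisation of (Z)-2-en-4-yn-1-ols to 2-alkylfurans, which also runs with aryl groups on the alkyne terminus. The one ring closes in the 5-exo-dig mode and no stereocentre is formed; the R centre in the chain is a remote spectator. The step needs oxygen attack at C4 rather than C5 (6-endo) and no interference by the chain alkene: the Z-alkene set in step 6 holds the CH2OH arm beside C4 on a short tether, and the chain lies trans to the alkyne across that same alkene and cannot reach it. Because C2 and C4 of furan A inherit their substituents directly from C4 and C2 of 19, the substitution pattern is fixed beforehand, and the neutral medium at low catalyst loading should spare the TBS ether and the acid-sensitive difurylmethane.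

**Step 10**
Reactants: 21 tert-butyl{[(2R,6E)-9-[5-(furan-3-ylmethyl)furan-3-yl]-2,6-dimethylnon-6-en-1-yl]oxy}dimethylsilane
Product: 22 (2R,6E)-9-[5-(furan-3-ylmethyl)furan-3-yl]-2,6-dimethylnon-6-en-1-ol
Conditions: TBAF, THF, 0 °C to rt
Reagents that add atoms: none
Why: Fluoride-induced desilylation is driven by the strong Si–F bond and runs without acid, which suits the difurylmethane.

**Step 11**
Reactants: 22 (2R,6E)-9-[5-(furan-3-ylmethyl)furan-3-yl]-2,6-dimethylnon-6-en-1-ol
Product: 23 (2R,6E)-9-[5-(furan-3-ylmethyl)furan-3-yl]-2,6-dimethylnon-6-enal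
Conditions: Dess–Martin periodinane, NaHCO3, CH2Cl2, 0 °C to rt
Reagents that add atoms: none
Why: Dess–Martin oxidation stops at the aldehyde and, buffered with NaHCO3, is mild enough neither to enolise the α-methyl stereocentre nor to attack the furans.

**Step 12**
Reactants: 24 4-hydroxy-3-methylfuran-2(5H)-one (3-methyltetronic acid)
Product: 25 4-methoxy-3-methylfuran-2(5H)-one
Conditions: Me2SO4, K2CO3, acetone, reflux
Reagents that add atoms: dimethyl sulfate, COS(=O)(=O)OC
Why: In this O-alkylation of a vinylogous carboxylic acid the hard electrophile methylates the tetronate anion on the C4 oxygen, which masks the acidic proton for the carbanion chemistry that follows.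

**Step 13**
Reactants: 23 (2R,6E)-9-[5-(furan-3-ylmethyl)furan-3-yl]-2,6-dimethylnon-6-enal; 25 4-methoxy-3-methylfuran-2(5H)-one
Product: 27 5-{(2R,6E)-9-[5-(furan-3-ylmethyl)furan-3-yl]-1-hydroxy-2,6-dimethylnon-6-en-1-yl}-4-methoxy-3-methylfuran-2(5H)-one as a mixture of epimers at the two new centres, via lithiated tetronate 26 (not isolated)
Conditions: 25, LDA, THF, −78 °C; then 23, −78 °C; AcOH
Reagents that add atoms: none
Why: In this vinylogous aldol addition LDA removes a C5 proton of 25 to give the aromatic 2-oxidofuran 26, which adds through C5 to the aldehyde at −78 °C faster than it enolises it; the two new stereocentres (ring C5 and the carbinol) form without control and are both erased in step 14.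

**Step 14**
Reactants: 27 5-{(2R,6E)-9-[5-(furan-3-ylmethyl)furan-3-yl]-1-hydroxy-2,6-dimethylnon-6-en-1-yl}-4-methoxy-3-methylfuran-2(5H)-one
Product: 29 (5Z)-5-{(2R,6E)-9-[5-(furan-3-ylmethyl)furan-3-yl]-2,6-dimethylnon-6-en-1-ylidene}-4-methoxy-3-methylfuran-2(5H)-one, via mesylate 28 (not isolated)
Conditions: MsCl, Et3N, CH2Cl2, 0 °C; then DBU, 0 °C to rt, short contact
Reagents that add atoms: none
Why: After mesylation, DBU removes the acidic C5 proton of 28 and the dienolate expels mesylate (E1cB elimination), which should favour the Z-ylidene tetronate because the E isomer would press the branched chain against the C4 methoxy group (allylic strain).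

**Step 15**
Reactants: 29 (5Z)-5-{(2R,6E)-9-[5-(furan-3-ylmethyl)furan-3-yl]-2,6-dimethylnon-6-en-1-ylidene}-4-methoxy-3-methylfuran-2(5H)-one
Product: 30 (5Z)-5-{(2R,6E)-9-[5-(furan-3-ylmethyl)furan-3-yl]-2,6-dimethylnon-6-en-1-ylidene}-4-hydroxy-3-methylfuran-2(5H)-one (CID54702820)
Conditions: LiCl, DMSO, 50 °C; then 1 M HCl, 0 °C
Reagents that add atoms: none
Why: In this Krapcho-type SN2 demethylation, established for methyl tetronates, chloride attacks the O-methyl carbon and expels the stabilised tetronate anion without touching either alkene geometry or the stereocentre, and cold dilute acid then frees the tetronic acid.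

**Compound list**
1 | (S)-3-bromo-2-methylpropan-1-ol | BrC[C@@H](C)CO | starting material
2 | [(2S)-3-bromo-2-methylpropoxy](tert-butyl)dimethylsilane | BrC[C@@H](C)CO[Si](C)(C)C(C)(C)C | intermediate
3 | (4-bromobut-1-yn-1-yl)trimethylsilane | C[Si](C)(C)C#CCCBr | starting material
4 | [4-(trimethylsilyl)but-3-yn-1-yl]magnesium bromide | C[Si](C)(C)C#CCC[Mg]Br | intermediate
5 | tert-butyldimethyl{[(2R)-2-methyl-7-(trimethylsilyl)hept-6-yn-1-yl]oxy}silane | C[Si](C)(C)C#CCCC[C@@H](C)CO[Si](C)(C)C(C)(C)C | intermediate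
6 | tert-butyldimethyl{[(2R)-2-methylhept-6-yn-1-yl]oxy}silane | C#CCCC[C@@H](C)CO[Si](C)(C)C(C)(C)C | intermediate
7 | oxirane (ethylene oxide) | C1CO1 | starting material
8 | [(1E,6R)-7-(TBSO)-2,6-dimethylhept-1-en-1-yl]dimethylalane | C[Al](C)/C=C(\C)CCC[C@@H](C)CO[Si](C)(C)C(C)(C)C | intermediate
9 | lithium butyl[(1E,6R)-7-(TBSO)-2,6-dimethylhept-1-en-1-yl]dimethylalanate | [Li+].CCCC[Al-](C)(C)/C=C(\C)CCC[C@@H](C)CO[Si](C)(C)C(C)(C)C | intermediate
10 | (3E,8R)-9-(TBSO)-4,8-dimethylnon-3-en-1-ol | OCC/C=C(\C)CCC[C@@H](C)CO[Si](C)(C)C(C)(C)C | intermediate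
11 | {[(2R,6E)-9-bromo-2,6-dimethylnon-6-en-1-yl]oxy}(tert-butyl)dimethylsilane | BrCC/C=C(\C)CCC[C@@H](C)CO[Si](C)(C)C(C)(C)C | intermediate
12 | prop-2-yn-1-ol (propargyl alcohol) | C#CCO | starting material
13 | [(3E,8R)-9-(TBSO)-4,8-dimethylnon-3-en-1-yl]magnesium bromide | Br[Mg]CC/C=C(\C)CCC[C@@H](C)CO[Si](C)(C)C(C)(C)C | intermediate
14 | chloromagnesium prop-2-yn-1-olate | C#CCO[Mg]Cl | intermediate
15 | five-membered chelate O–Mg–CH=C(chain)–CH2, 4-[(3E,8R)-9-(TBSO)-4,8-dimethylnon-3-en-1-yl]-5H-1,2-oxamagnesole | [Mg]1OCC(CC/C=C(\C)CCC[C@@H](C)CO[Si](C)(C)C(C)(C)C)=C1 | intermediate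
16 | (2Z)-2-[(3E,8R)-9-(TBSO)-4,8-dimethylnon-3-en-1-yl]-3-iodoprop-2-en-1-ol | OC/C(CC/C=C(\C)CCC[C@@H](C)CO[Si](C)(C)C(C)(C)C)=C\I | intermediate
17 | furan-3-carbaldehyde | O=Cc1ccoc1 | starting material
18 | 3-ethynylfuran | C#Cc1ccoc1 | intermediate
19 | (2Z)-2-[(3E,8R)-9-(TBSO)-4,8-dimethylnon-3-en-1-yl]-5-(furan-3-yl)pent-2-en-4-yn-1-ol | OC/C(CC/C=C(\C)CCC[C@@H](C)CO[Si](C)(C)C(C)(C)C)=C\C#Cc1ccoc1 | intermediate
20 | tert-butyl{[(2R,6E)-9-[(5Z)-5-(furan-3-ylmethylidene)-2,5-dihydrofuran-3-yl]-2,6-dimethylnon-6-en-1-yl]oxy}dimethylsilane | CC(C)(C)[Si](C)(C)OC[C@H](C)CCC/C(C)=C/CCC1=C/C(=C/c2ccoc2)OC1 | intermediate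
21 | tert-butyl{[(2R,6E)-9-[5-(furan-3-ylmethyl)furan-3-yl]-2,6-dimethylnon-6-en-1-yl]oxy}dimethylsilane | CC(C)(C)[Si](C)(C)OC[C@H](C)CCC/C(C)=C/CCc1coc(Cc2ccoc2)c1 | intermediate
22 | (2R,6E)-9-[5-(furan-3-ylmethyl)furan-3-yl]-2,6-dimethylnon-6-en-1-ol | OC[C@H](C)CCC/C(C)=C/CCc1coc(Cc2ccoc2)c1 | intermediate
23 | (2R,6E)-9-[5-(furan-3-ylmethyl)furan-3-yl]-2,6-dimethylnon-6-enal | O=C[C@H](C)CCC/C(C)=C/CCc1coc(Cc2ccoc2)c1 | intermediate
24 | 4-hydroxy-3-methylfuran-2(5H)-one (3-methyltetronic acid) | CC1=C(O)COC1=O | starting material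
25 | 4-methoxy-3-methylfuran-2(5H)-one | COC1=C(C)C(=O)OC1 | intermediate
26 | lithium 4-methoxy-3-methylfuran-2-olate (C5-lithiated tetronate) | [Li+].[O-]c1occ(OC)c1C | intermediate
27 | 5-{(2R,6E)-9-[5-(furan-3-ylmethyl)furan-3-yl]-1-hydroxy-2,6-dimethylnon-6-en-1-yl}-4-methoxy-3-methylfuran-2(5H)-one, ring C5 and carbinol centre uncontrolled | CC1=C(OC)C(C(O)[C@H](C)CCC/C(C)=C/CCc2coc(Cc3ccoc3)c2)OC1=O | intermediate
28 | methanesulfonate of 27 at the carbinol oxygen | CC1=C(OC)C(C(OS(C)(=O)=O)[C@H](C)CCC/C(C)=C/CCc2coc(Cc3ccoc3)c2)OC1=O | intermediate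
29 | (5Z)-5-{(2R,6E)-9-[5-(furan-3-ylmethyl)furan-3-yl]-2,6-dimethylnon-6-en-1-ylidene}-4-methoxy-3-methylfuran-2(5H)-one | CC1=C(OC)/C(=C/[C@H](C)CCC/C(C)=C/CCc2coc(Cc3ccoc3)c2)OC1=O | intermediate
30 | (5Z)-5-{(2R,6E)-9-[5-(furan-3-ylmethyl)furan-3-yl]-2,6-dimethylnon-6-en-1-ylidene}-4-hydroxy-3-methylfuran-2(5H)-one | CC1=C(O)/C(=C/[C@H](C)CCC/C(C)=C/CCc2coc(Cc3ccoc3)c2)OC1=O | target

Total step count: 15. Longest linear sequence: 13 steps from 1 (steps 1–6, 8–11, 13–15).

**Steps most likely to fail**

**Step 6.**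
- Risk: the chain Grignard reagent may be spent on deprotonating the acetylenic C–H faster than copper transfers it to the triple bond. A long primary alkyl group may also add sluggishly, so much of the most valuable intermediate would be lost by protonation.
- Fallback: cross-coupling replaces carbometalation. It sets out from 13 and 18 and comes back at 19.
- Anti-addition of Br2 to commercial methyl propiolate gives methyl (2E)-2,3-dibromoprop-2-enoate F1. Its less hindered C3–Br bond lies cis to the ester and undergoes site-selective Sonogashira coupling with 18 (Pd(PPh3)4, CuI, Et3N) to methyl (2E)-2-bromo-5-(furan-3-yl)pent-2-en-4-ynoate F2.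
- Transmetalation of 13 with ZnBr2 gives [(3E,8R)-9-(TBSO)-4,8-dimethylnon-3-en-1-yl]zinc bromide F3. Negishi coupling with F2 (PdCl2(dppf), THF) proceeds with retention to methyl (2Z)-2-[(3E,8R)-9-(TBSO)-4,8-dimethylnon-3-en-1-yl]-5-(furan-3-yl)pent-2-en-4-ynoate F4.
- DIBAL-H (CH2Cl2, −78 °C) then reduces the ester to 19. The cis relation of carbinol carbon and alkyne now stems from the anti-bromination, and about one equivalent of the chain reagent suffices.

**Step 9.**
- Risk: the electron-rich furyl group may polarise the gold-bound alkyne so that oxygen attacks the distal carbon (6-endo closure). Adventitious triflic acid may also erode the difurylmethane or the silyl ether during aromatisation.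
- Fallback: oxidative cyclodehydration of an ene-diol replaces alkyne activation. It sets out from 16 and 18 and comes back at 21.
- Hydroboration of 18 with dicyclohexylborane and oxidation with NaBO3 gives 2-(furan-3-yl)acetaldehyde F5.
- Nozaki–Hiyama–Kishi coupling of F5 with 16 (CrCl2, NiCl2 cat., DMF) tolerates the free hydroxyl and the enolisable aldehyde. It gives (2Z)-2-[(3E,8R)-9-(TBSO)-4,8-dimethylnon-3-en-1-yl]-5-(furan-3-yl)pent-2-ene-1,4-diol F6.
- MnO2 in CH2Cl2 oxidises the primary allylic alcohol. The product closes to 3-[(3E,8R)-9-(TBSO)-4,8-dimethylnon-3-en-1-yl]-5-(furan-3-ylmethyl)-2,5-dihydrofuran-2-ol F7, which loses water (PPTS cat.) to give 21.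

**Step 14.**
- Risk: the elimination may proceed with poor geometric selectivity. Prolonged contact with DBU may also enolise the extended system and erode the allylic stereocentre.
- Fallback: olefination replaces aldol–elimination. It sets out from 25 and 23, bypasses 27 and 28, and comes back at 29.
- Wohl–Ziegler bromination of 25 (NBS, AIBN, PhCF3, reflux) at the captodatively stabilised C5 gives 5-bromo-4-methoxy-3-methylfuran-2(5H)-one F8.
- Michaelis–Arbuzov reaction with P(OEt)3 gives diethyl (3-methoxy-4-methyl-5-oxo-2,5-dihydrofuran-2-yl)phosphonate F9.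
- Horner–Wadsworth–Emmons reaction of F9 with 23 (LiHMDS, THF, −78 to 0 °C) gives 29 directly under brief, cold basic conditions.

**Further compounds**
F1 | step 6 | methyl (2E)-2,3-dibromoprop-2-enoate | COC(=O)/C(Br)=C\Br
F2 | step 6 | methyl (2E)-2-bromo-5-(furan-3-yl)pent-2-en-4-ynoate | COC(=O)/C(Br)=C\C#Cc1ccoc1
F3 | step 6 | [(3E,8R)-9-(TBSO)-4,8-dimethylnon-3-en-1-yl]zinc bromide | Br[Zn]CC/C=C(\C)CCC[C@@H](C)CO[Si](C)(C)C(C)(C)C
F4 | step 6 | methyl (2Z)-2-[(3E,8R)-9-(TBSO)-4,8-dimethylnon-3-en-1-yl]-5-(furan-3-yl)pent-2-en-4-ynoate | COC(=O)/C(CC/C=C(\C)CCC[C@@H](C)CO[Si](C)(C)C(C)(C)C)=C\C#Cc1ccoc1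
F5 | step 9 | 2-(furan-3-yl)acetaldehyde | O=CCc1ccoc1
F6 | step 9 | (2Z)-2-[(3E,8R)-9-(TBSO)-4,8-dimethylnon-3-en-1-yl]-5-(furan-3-yl)pent-2-ene-1,4-diol | OC/C(CC/C=C(\C)CCC[C@@H](C)CO[Si](C)(C)C(C)(C)C)=C\C(O)Cc1ccoc1
F7 | step 9 | 3-[(3E,8R)-9-(TBSO)-4,8-dimethylnon-3-en-1-yl]-5-(furan-3-ylmethyl)-2,5-dihydrofuran-2-ol | OC1OC(Cc2ccoc2)C=C1CC/C=C(\C)CCC[C@@H](C)CO[Si](C)(C)C(C)(C)C
F8 | step 14 | 5-bromo-4-methoxy-3-methylfuran-2(5H)-one | COC1=C(C)C(=O)OC1Br
F9 | step 14 | diethyl (3-methoxy-4-methyl-5-oxo-2,5-dihydrofuran-2-yl)phosphonate | CCOP(=O)(OCC)C1OC(=O)C(C)=C1OC
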